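Numbering (guaiane): ring A (five-membered) is C1(OH)–C2–C3(=O)–C4(CH3)=C5; ring B (seven-membered) is C5–C6(OH)–C7(C11Me2OAc)–C8(OAng)–C9–C10(CH3)–C1; β is the face that carries the C10 methyl.
Enabling feature: in ring B the vicinal pair C1 (quaternary carbinol) and C10 (methyl-bearing methine) lies directly opposite C7, with C5–C6 and C8–C9 on either side. This is the pattern left by a [3,3] shift of a C6–C7–C8 cyclopropane that carries cis C5=C1 and C9=C10 arms.
Retrosynthetic cuts, in order: the two esters and the C3 oxygen; C6–O and C4–C15 (back to a C4 ketone with C5=C6); C8–O (back to C8=C9); C1–C10 (retro-Cope, restoring C6–C8); C9=C10; C5–C6; and the cyclopropane itself (C6 from iodoform added to a C7=C8 allylic alcohol).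
Forward: ring A is bought as 3-methoxycyclopent-2-enone. The three-membered ring is made and joined to it in one operation, the propenyl arm is added, and ring B arises by expansion of the cyclopropane.
Stereochemistry: a chiral dioxaborolane sets the cyclopropane (C7 survives to the target). The boat transition state relays this to C1 and C10, a silicon tether from O11 sets C8, and hydride attack anti to the C7 side chain sets C6.
Key step: step 9

Assumption: the (4R,5R)-dioxaborolane should steer the gem-dizinc carbenoid to the same face of 4 as it steers the parent zinc carbenoid on (E)-cinnamyl alcohol, which gives the (1S,2S) alcohol; if the sense proves opposite, the (4S,5S) ligand is used.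

Step 1
Reactants: 1 2-methylbut-3-en-2-ol
Product: 2 triethyl[(2-methylbut-3-en-2-yl)oxy]silane
Conditions: TESOTf, 2,6-lutidine, CH2Cl2, 0 °C
Reagents that add atoms: triethylsilyl trifluoromethanesulfonate, CC[Si](CC)(CC)OS(=O)(=O)C(F)(F)F
Why: A silyl triflate with a hindered pyridine base silylates even tertiary allylic alcohols (standard O-silylation), and the ether stops this oxygen from competing as a directing group in step 4.

Step 2
Reactants: 2 triethyl[(2-methylbut-3-en-2-yl)oxy]silane; 3 (Z)-but-2-ene-1,4-diol
Product: 4 (E)-4-methyl-4-[(triethylsilyl)oxy]pent-2-en-1-ol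
Conditions: second-generation Grubbs catalyst (H2IMes)(PCy3)Cl2Ru=CHPh (3 mol %), 1,4-benzoquinone (10 mol %), CH2Cl2, 40 °C
Reagents that add atoms: none
Why: Olefin cross-metathesis of a slow alkene with a fully substituted allylic carbon and a fast primary allylic alcohol partner favours the cross product, and the bulky allylic centre enforces the E alkene that later places C7 trans to C8.

Step 3
Reactants: 5 3-methoxycyclopent-2-en-1-one
Product: 6 2-iodo-3-methoxycyclopent-2-en-1-one
Conditions: N-iodosuccinimide, MeCN, rt, dark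
Reagents that add atoms: N-iodosuccinimide, O=C1CCC(=O)N1I
Why: The α-carbon of a vinylogous ester is its nucleophilic site, so electrophilic iodination there gives the α-iodo enone needed for cross-coupling.

Step 4
Reactants: 4 (E)-4-methyl-4-[(triethylsilyl)oxy]pent-2-en-1-ol; 6 2-iodo-3-methoxycyclopent-2-en-1-one
Product: 9 2-[(1R,2S,3S)-2-(hydroxymethyl)-3-{2-[(triethylsilyl)oxy]propan-2-yl}cyclopropyl]-3-methoxycyclopent-2-en-1-one, via cyclopropylzinc iodide 7 (not isolated), via bicyclic butylborinate 8 (not isolated)
Conditions: Et2Zn, I2, CHI3, (4R,5R)-2-butyl-N,N,N′,N′-tetramethyl-1,3,2-dioxaborolane-4,5-dicarboxamide, CH2Cl2/Et2O, 0 °C to rt; then 6, Pd(PPh3)4 (5 mol %), aq K3PO4, THF, 60 °C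
Reagents that add atoms: iodoform, C(I)(I)I
Why: The directed Simmons–Smith-type zinco-cyclopropanation with (IZn)2CHI is stereospecific for the E alkene (C7 trans to C8), the boron-bound alkoxide selects the alkene face and holds the remaining C–Zn bond syn to CH2O, and boron–zinc exchange followed by Suzuki–Miyaura coupling replaces the metal by C5 with retention, so C6, C7 and C8 are set with the two future arms cis.

Step 5
Reactants: 9 cyclopropylmethanol from step 4
Product: 10 (cyclopropane configuration as in 9) 2-(2-methoxy-5-oxocyclopent-1-en-1-yl)-3-{2-[(triethylsilyl)oxy]propan-2-yl}cyclopropane-1-carbaldehyde, CHO cis to the enone ring and trans to the side chain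
Conditions: Dess–Martin periodinane, NaHCO3, CH2Cl2, 0 °C to rt
Reagents that add atoms: none
Why: Buffered Dess–Martin oxidation stops at the aldehyde, does not epimerise C8, and leaves the silyl ether and the vinylogous ester untouched.

Step 6
Reactants: 10 cis-aldehyde; 11 5-(ethylsulfonyl)-1-phenyl-1H-tetrazole
Product: 12 3-methoxy-2-[cis-2-((E)-prop-1-enyl)-trans-3-{2-[(triethylsilyl)oxy]propan-2-yl}cyclopropyl]cyclopent-2-en-1-one (configuration as in 9)
Conditions: 11, KN(SiMe3)2, DME, −60 °C; then 10, to rt
Reagents that add atoms: none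
Why: Julia–Kocienski olefination with a phenyltetrazolyl sulfone and a potassium base in DME favours the E alkene (anti addition, Smiles rearrangement, elimination), and the metallated sulfone attacks the aldehyde far faster than the vinylogous ester.

Step 7
Reactants: 12 methoxy enone
Product: 13 3-hydroxy-2-[cis-2-((E)-prop-1-enyl)-trans-3-{2-[(triethylsilyl)oxy]propan-2-yl}cyclopropyl]cyclopent-2-en-1-one (enol form of the 2-substituted cyclopentane-1,3-dione)
Conditions: NaOH (1 M aq), THF/MeOH, 35 °C; then HCl (1 M) to pH 4–5, 0 °C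
Reagents that add atoms: sodium hydroxide, [Na+].[OH-]
Why: Hydroxide adds to the β-carbon of the vinylogous ester and expels methoxide (saponification by addition–elimination), which frees the symmetric 1,3-dione without acid strong enough to ionise the cyclopropylcarbinyl silyl ether.

Step 8
Reactants: 13 dione (enol form)
Product: 14 3-(tert-butyldimethylsilyloxy)-2-[cis-2-((E)-prop-1-enyl)-trans-3-{2-[(triethylsilyl)oxy]propan-2-yl}cyclopropyl]cyclopent-2-en-1-one
Conditions: TBSCl, Et3N, CH2Cl2, 0 °C to rt; filtration under argon, used directly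
Reagents that add atoms: tert-butyldimethylsilyl chloride, CC(C)(C)[Si](C)(C)Cl
Why: The acidic enol is O-silylated under mild base (silyl enol ether formation), and because the two carbonyl groups are equivalent only one vinylogous silyl ester can form.

Step 9
Reactants: 14 cis-divinylcyclopropane
Product: 15 1α-(tert-butyldimethylsilyloxy)-11-(triethylsilyloxy)-15-norguaia-5,8-dien-4-one (7β side chain, 10β-methyl)
Conditions: toluene (degassed, 0.02 M), BHT (cat.), base-washed sealed tube, 110 °C
Reagents that add atoms: none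
Why: On heating, the two cis alkenyl arms of 14 fold over the three-membered ring, and a concerted suprafacial [3,3] shift through the endo-boat transition state forms C1–C10 while the strained C6–C8 bond breaks, leaving C5=C6 and C8=C9 as ring-cis alkenes. The closest known reaction type is the divinylcyclopropane–cycloheptadiene (Cope) rearrangement of cis-2-alkenylcyclopropyl enones and silyl enol ethers to hydroazulenes, in which inward alkoxy groups and fully substituted termini are each tolerated at higher temperature. Ring B closes pericyclically as a three-to-seven ring expansion, so no exo or endo trajectory has to be met, and loss of cyclopropane strain together with the new C4 enone conjugation makes the step irreversible. C1 is fixed by the ring-locked geometry of C5=C1 (C2 outward, silyloxy inward) and C10 by the E geometry of the propenyl arm, so C2, the C10 methyl and the C7 side chain (trans to both arms) all end on the β face and O1 on the α face. The boat pathway must outrun C6–C8 homolysis and silyl loss; in its favour, no cis sp3 C–H is available for a homodienyl hydrogen shift, the C7 position facing the inward oxygen carries only hydrogen, and only one enol silane exists.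

Step 10
Reactants: 15 Cope product
Product: 16 11-hydroxy-1α-(tert-butyldimethylsilyloxy)-15-norguaia-5,8-dien-4-one
Conditions: HF·pyridine, pyridine, THF, 0 °C
Reagents that add atoms: none
Why: Buffered HF·pyridine discriminates between silyl ethers by size (selective desilylation), so the triethylsilyl ether should be cleaved while the bulkier silyl ether on C1 stays.

Step 11
Reactants: 16 tertiary alcohol
Product: 17 11-(dimethylsilyloxy)-1α-(tert-butyldimethylsilyloxy)-15-norguaia-5,8-dien-4-one
Conditions: Me2SiHCl, Et3N, DMAP (cat.), CH2Cl2, 0 °C to rt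
Reagents that add atoms: chlorodimethylsilane, C[SiH](C)Cl
Why: Small chlorosilanes silylate tertiary alcohols readily (O-silylation), which installs the Si–H tether for the next step.

Step 12
Reactants: 17 hydrosilyl ether
Product: 19 8β,11-dihydroxy-1α-(tert-butyldimethylsilyloxy)-15-norguai-5-en-4-one, via oxasilolane 18 (not isolated)
Conditions: Pt2[(CH2=CHSiMe2)2O]3 (0.5 mol %), toluene, 50 °C; then 30% H2O2, KF, KHCO3, THF/MeOH, 0 °C to rt
Reagents that add atoms: hydrogen peroxide, OO
Why: Platinum-catalysed intramolecular hydrosilylation of a homoallylic silyl ether closes the five-membered oxasilolane in the exo mode, so silicon goes to C8 (not C9) from the β face on which the C7 side chain lies, and Tamao oxidation replaces it by hydroxyl with retention to set 8β-OH, the conjugated trisubstituted C5=C6 being far less reactive.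

Step 13
Reactants: 19 diol; 20 angelic acid [(Z)-2-methylbut-2-enoic acid]
Product: 22 8β-angeloyloxy-11-hydroxy-1α-(tert-butyldimethylsilyloxy)-15-norguai-5-en-4-one, via mixed anhydride 21 (not isolated)
Conditions: 20, 2,4,6-trichlorobenzoyl chloride, Et3N, toluene, rt; then 19, 80 °C
Reagents that add atoms: none
Why: Acylation through the 2,4,6-trichlorobenzoyl mixed anhydride (Yamaguchi-type esterification without nucleophilic catalyst) is the established way to transfer the angeloyl group without Z to E isomerisation, and only the secondary 8-OH should react.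

Step 14
Reactants: 22 angelate
Product: 23 11-acetoxy-8β-angeloyloxy-1α-(tert-butyldimethylsilyloxy)-15-norguai-5-en-4-one
Conditions: Ac2O, DMAP, Et3N, CH2Cl2, 35 °C
Reagents that add atoms: acetic anhydride, CC(=O)OC(C)=O
Why: DMAP-catalysed acyl transfer esterifies the tertiary 11-OH at the stage where C6 is still sp2 and the surroundings are least crowded.

Step 15
Reactants: 23 keto diester
Product: 24 11-acetoxy-8β-angeloyloxy-4-hydroxy-1α-(tert-butyldimethylsilyloxy)guai-5-ene (either C4 epimer serves)
Conditions: MeLi, CeCl3, THF, −78 °C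
Reagents that add atoms: methyllithium, [Li]C
Why: The weakly basic organocerium reagent (Imamoto conditions) adds 1,2 to the enone carbonyl at −78 °C much faster than to the hindered tertiary acetate or the conjugated angelate, and the new C4 centre is erased in step 16.

Step 16
Reactants: 24 tertiary allylic alcohol
Product: 25 11-acetoxy-8β-angeloyloxy-1α-(tert-butyldimethylsilyloxy)guai-4-en-6-one
Conditions: pyridinium chlorochromate [C5H5NH][CrO3Cl], 4 Å MS, CH2Cl2, rt
Reagents that add atoms: pyridinium chlorochromate, [O-][Cr](=O)(=O)Cl.c1cc[nH+]cc1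
Why: In the Babler–Dauben oxidative transposition the tertiary allylic chromate ester shifts [3,3] to C6 and is oxidised there, giving the C4=C5 enone from either C4 epimer under conditions too mild to enolise C7.

Step 17
Reactants: 25 enone
Product: 26 11-acetoxy-8β-angeloyloxy-6β-hydroxy-1α-(tert-butyldimethylsilyloxy)guai-4-ene
Conditions: NaBH4, CeCl3·7H2O, MeOH, −78 to −40 °C
Reagents that add atoms: none
Why: Luche reduction gives 1,2-reduction only, and hydride should reach C6 from the α face, away from the adjacent β-oriented C7 side chain and the 8β-ester, which sets the 6β-alcohol.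

Step 18
Reactants: 26 allylic alcohol
Product: 27 11-acetoxy-8β-angeloyloxy-6β-(triethylsilyloxy)-1α-(tert-butyldimethylsilyloxy)guai-4-ene
Conditions: TESOTf, 2,6-lutidine, CH2Cl2, −78 °C
Reagents that add atoms: triethylsilyl trifluoromethanesulfonate, CC[Si](CC)(CC)OS(=O)(=O)C(F)(F)F
Why: The only free hydroxyl is silylated under non-nucleophilic conditions (O-silylation) that do not provoke acyl migration, which protects it from the oxidant of step 19.

Step 19
Reactants: 27 bis-silyl ether
Product: 28 11-acetoxy-8β-angeloyloxy-6β-(triethylsilyloxy)-1α-(tert-butyldimethylsilyloxy)guai-4-en-3-one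
Conditions: dirhodium tetracaprolactamate Rh2(cap)4 (1 mol %), t-BuOOH (70% aq), 1,2-dichloroethane, 40 °C
Reagents that add atoms: tert-butyl hydroperoxide, CC(C)(C)OO
Why: Dirhodium-caprolactamate/hydroperoxide allylic oxidation (hydrogen abstraction by the tert-butylperoxy radical) turns ring methylenes next to alkenes into enones, and C3–H2 is the only unhindered secondary allylic site, since C1 is quaternary, C15 is primary and C6–H is shielded by two silyl ethers.

Step 20
Reactants: 28 protected target
Product: 29 (1R,6R,7S,8R,10S)-11-acetoxy-8β-angeloyloxy-1α,6β-dihydroxyguai-4-en-3-one (CNP0273287.1)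
Conditions: HF·pyridine, MeCN, 0 °C to rt
Reagents that add atoms: none
Why: Fluoride-mediated global desilylation under mildly acidic conditions removes both silyl ethers without touching the esters, and β-elimination of the 1-OH is blocked because it would create a cyclopentadienone.

Compound list
1 | 2-methylbut-3-en-2-ol | C=CC(C)(C)O | starting material
2 | triethyl[(2-methylbut-3-en-2-yl)oxy]silane | C=CC(C)(C)O[Si](CC)(CC)CC | intermediate
3 | (Z)-but-2-ene-1,4-diol | OC/C=C\CO | starting material
4 | (E)-4-methyl-4-[(triethylsilyl)oxy]pent-2-en-1-ol | OC/C=C/C(C)(C)O[Si](CC)(CC)CC | intermediate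
5 | 3-methoxycyclopent-2-en-1-one | COC1=CC(=O)CC1 | starting material
6 | 2-iodo-3-methoxycyclopent-2-en-1-one | COC1=C(I)C(=O)CC1 | intermediate
7 | cyclopropylzinc iodide (zinc on C6 cis to CH2O, drawn as its iodozinc alkoxide) | I[Zn][C@H]1[C@H](C(C)(C)O[Si](CC)(CC)CC)[C@H]1CO[Zn]I | intermediate
8 | bicyclic butylborinate (2-butyl-3-oxa-2-borabicyclo[3.1.0]hexane with the exo C7 side chain) | CCCCB1OC[C@H]2[C@@H]1[C@@H]2C(C)(C)O[Si](CC)(CC)CC | intermediate
9 | 2-[(1R,2S,3S)-2-(hydroxymethyl)-3-{2-[(triethylsilyl)oxy]propan-2-yl}cyclopropyl]-3-methoxycyclopent-2-en-1-one | COC1=C(C(=O)CC1)[C@H]2[C@H](C(C)(C)O[Si](CC)(CC)CC)[C@H]2CO | intermediate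
10 | cis-aldehyde of 9 | COC1=C(C(=O)CC1)[C@H]2[C@H](C(C)(C)O[Si](CC)(CC)CC)[C@H]2C=O | intermediate
11 | 5-(ethylsulfonyl)-1-phenyl-1H-tetrazole | CCS(=O)(=O)c1nnnn1-c1ccccc1 | starting material
12 | methoxy enone with cis (E)-propenyl arm | COC1=C(C(=O)CC1)[C@H]2[C@H](C(C)(C)O[Si](CC)(CC)CC)[C@H]2/C=C/C | intermediate
13 | 2-substituted cyclopentane-1,3-dione (enol form) | O=C1CCC(O)=C1[C@H]2[C@H](C(C)(C)O[Si](CC)(CC)CC)[C@H]2/C=C/C | intermediate
14 | silyl enol ether, cis-divinylcyclopropane (Cope precursor) | O=C1CCC(O[Si](C)(C)C(C)(C)C)=C1[C@H]2[C@H](C(C)(C)O[Si](CC)(CC)CC)[C@H]2/C=C/C | intermediate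
15 | 1α-OTBS, 11-OTES 15-norguaia-5,8-dien-4-one (Cope product) | C[C@H]1C=C[C@@H](C(C)(C)O[Si](CC)(CC)CC)C=C2C(=O)CC[C@@]12O[Si](C)(C)C(C)(C)C | intermediate
16 | 11-hydroxy dienone | C[C@H]1C=C[C@@H](C(C)(C)O)C=C2C(=O)CC[C@@]12O[Si](C)(C)C(C)(C)C | intermediate
17 | 11-O-dimethylsilyl dienone | C[C@H]1C=C[C@@H](C(C)(C)O[SiH](C)C)C=C2C(=O)CC[C@@]12O[Si](C)(C)C(C)(C)C | intermediate
18 | cis-fused oxasilolane (Si on C8β, O on C11) | C[C@H]1C[C@@H]3[C@@H](C(C)(C)O[Si]3(C)C)C=C2C(=O)CC[C@@]12O[Si](C)(C)C(C)(C)C | intermediate
19 | 8β,11-diol enone | C[C@H]1C[C@@H](O)[C@@H](C(C)(C)O)C=C2C(=O)CC[C@@]12O[Si](C)(C)C(C)(C)C | intermediate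
20 | angelic acid | C/C=C(/C)C(=O)O | starting material
21 | angelic 2,4,6-trichlorobenzoic anhydride | C/C=C(/C)C(=O)OC(=O)c1c(Cl)cc(Cl)cc1Cl | intermediate
22 | 8β-angelate, 11-ol | C[C@H]1C[C@@H](OC(=O)/C(C)=C\C)[C@@H](C(C)(C)O)C=C2C(=O)CC[C@@]12O[Si](C)(C)C(C)(C)C | intermediate
23 | 8β-angelate, 11-acetate, 4-ketone | C[C@H]1C[C@@H](OC(=O)/C(C)=C\C)[C@@H](C(C)(C)OC(C)=O)C=C2C(=O)CC[C@@]12O[Si](C)(C)C(C)(C)C | intermediate
24 | C4 tertiary allylic alcohol (C4 left undefined on purpose) | C[C@H]1C[C@@H](OC(=O)/C(C)=C\C)[C@@H](C(C)(C)OC(C)=O)C=C2C(C)(O)CC[C@@]12O[Si](C)(C)C(C)(C)C | intermediate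
25 | guai-4-en-6-one | C[C@H]1C[C@@H](OC(=O)/C(C)=C\C)[C@@H](C(C)(C)OC(C)=O)C(=O)C2=C(C)CC[C@@]12O[Si](C)(C)C(C)(C)C | intermediate
26 | 6β-alcohol | C[C@H]1C[C@@H](OC(=O)/C(C)=C\C)[C@@H](C(C)(C)OC(C)=O)[C@@H](O)C2=C(C)CC[C@@]12O[Si](C)(C)C(C)(C)C | intermediate
27 | 6β-OTES ether | C[C@H]1C[C@@H](OC(=O)/C(C)=C\C)[C@@H](C(C)(C)OC(C)=O)[C@@H](O[Si](CC)(CC)CC)C2=C(C)CC[C@@]12O[Si](C)(C)C(C)(C)C | intermediate
28 | guai-4-en-3-one, bis-silyl ether | C[C@H]1C[C@@H](OC(=O)/C(C)=C\C)[C@@H](C(C)(C)OC(C)=O)[C@@H](O[Si](CC)(CC)CC)C2=C(C)C(=O)C[C@@]12O[Si](C)(C)C(C)(C)C | intermediate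
29 | 11-acetoxy-8β-angeloyloxy-1α,6β-dihydroxyguai-4-en-3-one | C/C=C(/C)C(=O)O[C@@H]1C[C@H](C)[C@]2(O)CC(=O)C(C)=C2[C@H](O)[C@@H]1C(C)(C)OC(C)=O | target

Total step count: 20. Longest linear sequence: 19 (steps 1, 2 and 4–20; step 3 is a one-step branch).

Steps most likely to fail

Step 9. The inward silyloxy group and the loss of push–pull conjugation may raise the barrier so far that hydrolysis or transfer of the vinylogous silyl group, or stereorandomising homolysis of C6–C8, overtakes the shift. The fallback sets out from 13 and moves the rearrangement onto a carbon-protected enol ether, which can be purified and heated much harder. Mitsunobu etherification of 13 with 4-methoxybenzyl alcohol (PPh3, DIAD, THF) should give the 4-methoxybenzyl enol ether F1. Thermolysis in 1,2-dichlorobenzene at 150–170 °C should give the tertiary 4-methoxybenzyl ether F2. DDQ in buffered CH2Cl2 then frees the tertiary 1α-alcohol F3, and TBSOTf/2,6-lutidine returns to 15.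

Step 4. Boron–zinc exchange may stay incomplete, the cyclopropylmetal may be protonated, or transmetalation of the hindered borinate to palladium may be slower than decay of the iodo enone. The fallback sets out from 2, makes C8 rather than C6 the carbene carbon, and isolates every organoboron stage. Cross-metathesis of 2 with vinylboronic acid pinacol ester (second-generation Grubbs catalyst) gives the (E)-alkenylboronate F4. Cyclopropanation with ethyl diazoacetate follows, using Cu(MeCN)4PF6 (monovalent copper) and the tert-butyl bis(oxazoline) enantiomer that leads to the series of 9. It should place the ester trans to the bulky C7 group and hence cis to boron, giving the cyclopropylboronate ester F5. Reduction with i-Bu2AlH at −78 °C gives the boronate alcohol F6. A separate Suzuki–Miyaura coupling with 6 (Pd(OAc)2, 2-dicyclohexylphosphino-2′,6′-dimethoxybiphenyl, K3PO4, toluene/water) returns to 9.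

Step 19. Hydrogen abstraction at the α-silyloxy allylic C6–H, or at the C15 methyl, may compete with abstraction at C3 and lead to re-oxidation at C6. The fallback sets out from 26 and replaces the electron-releasing silyl ether by an electron-withdrawing ester, which deactivates C6–H toward the electrophilic peroxy radical. Chloroacetic anhydride and pyridine give the 6β-chloroacetate F7. Allylic oxidation (Rh2(cap)4/t-BuOOH or CrO3·3,5-dimethylpyrazole) gives the 3-ketone chloroacetate F8. Thiourea and NaHCO3 in ethanol remove only the chloroacetate to give the 1-O-silyl 6β-alcohol F9, and HF·pyridine returns to the route at 29.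

Further compounds
F1 | step 9 | 4-methoxybenzyl enol ether of dione 13 | COc1ccc(COC2=C(C(=O)CC2)[C@H]3[C@H](C(C)(C)O[Si](CC)(CC)CC)[C@H]3/C=C/C)cc1
F2 | step 9 | 1α-(4-methoxybenzyloxy)-11-(triethylsilyloxy)-15-norguaia-5,8-dien-4-one | C[C@H]1C=C[C@@H](C(C)(C)O[Si](CC)(CC)CC)C=C2C(=O)CC[C@@]12OCc3ccc(OC)cc3
F3 | step 9 | 1α-hydroxy-11-(triethylsilyloxy)-15-norguaia-5,8-dien-4-one | C[C@H]1C=C[C@@H](C(C)(C)O[Si](CC)(CC)CC)C=C2C(=O)CC[C@@]12O
F4 | step 4 | (E)-alkenylboronate, pinacol ester | CC1(C)OB(/C=C/C(C)(C)O[Si](CC)(CC)CC)OC1(C)C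
F5 | step 4 | ethyl cyclopropanecarboxylate with cis boronate and trans side chain | CCOC(=O)[C@H]1[C@@H](B2OC(C)(C)C(C)(C)O2)[C@@H]1C(C)(C)O[Si](CC)(CC)CC
F6 | step 4 | cyclopropylmethanol with cis boronate and trans side chain | OC[C@H]1[C@@H](B2OC(C)(C)C(C)(C)O2)[C@@H]1C(C)(C)O[Si](CC)(CC)CC
F7 | step 19 | 6β-chloroacetate of 26 | C[C@H]1C[C@@H](OC(=O)/C(C)=C\C)[C@@H](C(C)(C)OC(C)=O)[C@@H](OC(=O)CCl)C2=C(C)CC[C@@]12O[Si](C)(C)C(C)(C)C
F8 | step 19 | 6β-chloroacetoxy guai-4-en-3-one | C[C@H]1C[C@@H](OC(=O)/C(C)=C\C)[C@@H](C(C)(C)OC(C)=O)[C@@H](OC(=O)CCl)C2=C(C)C(=O)C[C@@]12O[Si](C)(C)C(C)(C)C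
F9 | step 19 | 1-O-TBS ether of the target | C[C@H]1C[C@@H](OC(=O)/C(C)=C\C)[C@@H](C(C)(C)OC(C)=O)[C@@H](O)C2=C(C)C(=O)C[C@@]12O[Si](C)(C)C(C)(C)C
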